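**Retrosynthetic overview**

1. Ring B (the cyclohexa-2,4-dienone C3a–C4–C5–C6–C7–C7a) is made last and in one operation by cutting C3a=C4 and C5–C6. This gives a two-carbon piece C4–C5 (carrying OMe and allyl) and a four-carbon piece C6–C7–C7a–C3a that already carries ring A.
2. Enabling feature: in ring B, C6=O and the enol-ether carbon C7a (bonded to O1) are a masked acetoacetyl unit, so C6 is an acyl/ketene electrophile and C3a its γ-nucleophile. The quaternary C5 lies α to C4, which stands at the aldehyde oxidation level (the C3a=C4 alkene), so C5 can be an enamine carbon and C4 an iminium carbon.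
3. Key step: the vinylketene from an (oxolan-2-ylidene)acetyl chloride and a chiral enamine of racemic 2-methoxypent-4-enal undergo a formal [4+2] annulation with loss of the amine; both aldehyde enantiomers converge on (5R).
4. Ring A (oxolane O1–C2–C3–C3a–C7a) is formed first as the trans γ-lactone, by anti-crotylboration of 3,4,5-trimethoxybenzaldehyde, hydroboration and oxidative lactonisation. The lactone carbonyl (future C7a) is then extended to the ylidene acetate (C7, C6).
5. Order of ring formation: ring A (step 3), then ring B (step 10).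

Key step: step 10

Assumption: the (E)-crotylborane made from (−)-Ipc2BOMe is taken to add to the Si face of the aryl aldehyde, as it does with benzaldehyde, which gives the (1S,2S) alcohol.

**Route**

Step 1
Reactants: 1 3,4,5-trimethoxybenzaldehyde
Product: 3 (1S,2S)-2-methyl-1-(3,4,5-trimethoxyphenyl)but-3-en-1-ol, via borinate ester 2 (not isolated)
Conditions: (E)-but-2-ene, KOtBu, n-BuLi, THF, −78 to −45 °C; (−)-Ipc2BOMe, −78 °C; BF3·OEt2; then 1, −78 °C; then NaOH, H2O2, 0 °C to rt
Reagents that add atoms: (E)-but-2-ene, C/C=C/C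
Why: Brown crotylboration, in which the closed chair transition state turns the E geometry of the crotylborane into the anti relation of OH and Me and the isopinocampheyl groups direct attack to the Si face of the aldehyde, setting both stereocentres as (1S,2S).

Step 2
Reactants: 3 (1S,2S)-2-methyl-1-(3,4,5-trimethoxyphenyl)but-3-en-1-ol
Product: 5 (1S,2S)-2-methyl-1-(3,4,5-trimethoxyphenyl)butane-1,4-diol, via organoborane 4 (not isolated)
Conditions: 9-BBN (2.5 equiv), THF, 0 °C to rt; then NaOH, H2O2, 0 °C
Reagents that add atoms: hydrogen peroxide, OO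
Why: Anti-Markovnikov hydroboration–oxidation of the terminal alkene with the bulky 9-BBN should place the hydroxyl on the terminal carbon without involving the stereocentres.

Step 3
Reactants: 5 (1S,2S)-2-methyl-1-(3,4,5-trimethoxyphenyl)butane-1,4-diol
Product: 7 (4S,5S)-4-methyl-5-(3,4,5-trimethoxyphenyl)oxolan-2-one, via lactol 6 (not isolated)
Conditions: TEMPO (0.2 equiv), PhI(OAc)2 (2.5 equiv), CH2Cl2, rt
Reagents that add atoms: none
Why: Oxidative lactonisation, in which TEMPO/PhI(OAc)2 oxidises the primary alcohol selectively, the hydroxy aldehyde closes to lactol 6 and is oxidised on to the γ-lactone, so that the anti diol gives the trans lactone with both stereocentres untouched.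

Step 4
Reactants: 7 (4S,5S)-4-methyl-5-(3,4,5-trimethoxyphenyl)oxolan-2-one
Product: 9 methyl 2-[(4S,5S)-2-hydroxy-4-methyl-5-(3,4,5-trimethoxyphenyl)oxolan-2-yl]acetate (anomeric mixture), via lithium hemiketal alkoxide 8 (not isolated)
Conditions: MeOAc, LiN(iPr)2 (2.2 equiv), THF, −78 °C; then 7, −78 °C; then AcOH, −78 °C to rt
Reagents that add atoms: methyl acetate, CC(=O)OC
Why: Crossed Claisen-type addition of the lithium enolate of methyl acetate to the lactone carbonyl should stop at the tetrahedral alkoxide at −78 °C and give, after protonation, the β-keto ester in its cyclic hemiketal form.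

Step 5
Reactants: 9 methyl 2-[(4S,5S)-2-hydroxy-4-methyl-5-(3,4,5-trimethoxyphenyl)oxolan-2-yl]acetate
Product: 10 methyl (2E)-2-[(4S,5S)-4-methyl-5-(3,4,5-trimethoxyphenyl)oxolan-2-ylidene]acetate
Conditions: TsOH·H2O (0.05 equiv), 4 Å MS, toluene, 50 °C
Reagents that add atoms: none
Why: Acid-catalysed dehydration of the hemiketal through the ring oxocarbenium ion should give the exocyclic enol ether conjugated with the ester (a vinylogous carbonate) as the thermodynamic E isomer; the geometry has no consequence later.

Step 6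
Reactants: 10 methyl (2E)-2-[(4S,5S)-4-methyl-5-(3,4,5-trimethoxyphenyl)oxolan-2-ylidene]acetate
Product: 11 potassium (2E)-2-[(4S,5S)-4-methyl-5-(3,4,5-trimethoxyphenyl)oxolan-2-ylidene]acetate
Conditions: KOSiMe3 (1.2 equiv), THF, rt
Reagents that add atoms: potassium trimethylsilanolate, C[Si](C)(C)[O-].[K+]
Why: Anhydrous ester cleavage with potassium trimethylsilanolate should give the potassium carboxylate directly, so that the acid-labile β-alkoxyacrylic acid is never set free.

Step 7
Reactants: 12 methyl methoxyacetate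
Product: 14 methyl 2-methoxypent-4-enoate (racemic), via lithium enolate 13 (not isolated)
Conditions: LiN(iPr)2, THF, −78 °C; allyl bromide, DMPU, −78 to 0 °C
Reagents that add atoms: allyl bromide, C=CCBr
Why: Enolate alkylation (SN2) of the α-alkoxy ester with allyl bromide; the new stereocentre is left racemic on purpose, as step 9 erases it.

Step 8
Reactants: 14 methyl 2-methoxypent-4-enoate
Product: 16 2-methoxypent-4-enal (racemic), via aluminium hemiacetal 15 (not isolated)
Conditions: iBu2AlH (1.1 equiv), CH2Cl2, −78 °C; then MeOH, aqueous KNa tartrate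
Reagents that add atoms: none
Why: Partial reduction of the α-alkoxy ester with iBu2AlH at −78 °C should stop at the chelated aluminium hemiacetal 15, which releases the aldehyde only on work-up.

Step 9
Reactants: 16 2-methoxypent-4-enal; 17 (2R,5R)-2,5-diphenylpyrrolidine
Product: 18 (2R,5R)-1-[(1Z)-2-methoxypenta-1,4-dien-1-yl]-2,5-diphenylpyrrolidine
Conditions: 4 Å MS, PhCO2H (0.05 equiv), benzene, rt to 40 °C; used crude
Reagents that add atoms: none
Why: Enamine condensation erases the α-stereocentre of racemic 16, and equilibration through the iminium ion should favour the Z isomer, in which the small methoxy group and not the allyl group lies cis to the hindered nitrogen (allylic 1,3-strain, cis effect of vicinal heteroatoms).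

Step 10
Reactants: 11 potassium (2E)-2-[(4S,5S)-4-methyl-5-(3,4,5-trimethoxyphenyl)oxolan-2-ylidene]acetate; 18 (2R,5R)-1-[(1Z)-2-methoxypenta-1,4-dien-1-yl]-2,5-diphenylpyrrolidine
Product: 23 (2S,3S,5R)-5-allyl-5-methoxy-3-methyl-2-(3,4,5-trimethoxyphenyl)-2,3-dihydrobenzofuran-6(5H)-one, via acid chloride 19 (not isolated), via vinylketene 20 (not isolated), via iminium dienolate 21 (not isolated), via aminocyclohexenone 22 (not isolated)
Conditions: 11, (COCl)2 (1.05 equiv), DMF (cat.), CH2Cl2, 0 °C, then evaporation; then slow addition to 18 (1.1 equiv) and iPr2NEt (1.2 equiv), CH2Cl2, −78 °C to rt; then SiO2, rt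
Reagents that add atoms: none
Why: Proposed new method: (COCl)2 turns 11 into acid chloride 19, iPr2NEt removes HCl across C6/C3a (1,4-elimination) to give vinylketene 20, the enamine carbon C5 of 18 adds to the ketene carbon C6 (C5–C6 bond) to give iminium dienolate 21, the γ-carbon C3a of the dienolate adds to the iminium carbon C4 (C3a–C4 bond), and the vinylogous β-amino ketone 22 expels the pyrrolidine by E1cB to leave the C3a=C4 double bond of 23. The closest known reaction type is the formal [4+2] annulation of vinylketenes (made from α,β-unsaturated acid chlorides and a tertiary amine) with aldehyde enamines, which after loss of the amine gives 6,6-disubstituted cyclohexa-2,4-dienones and is an extension of the Stork enamine acylation; not yet shown are the β-alkoxy vinylketene, the α-alkoxy enamine and stereocontrol by a C2-symmetric amine that leaves in the same step. Ring B is closed by a 6-(enolendo)-exo-trig vinylogous Mannich addition. C5, the only new stereocentre that persists, is set in the C5–C6 bond formation: in the Z enamine the phenyl group on the pyrrolidine carbon next to C5 covers one face, and attack of C6 on the open face should give (5R), so that both enantiomers of aldehyde 16 end in one configuration; C3a and C4 are transient stereocentres and are erased by the elimination. The step needs γ- over α-closure of the dienolate (six- against four-membered ring) and C- over N-acylation: the quaternary C5 rules out enamide formation, α-closure to the aminocyclobutanone is reversible by retro-Mannich opening, and the irreversible loss of amine from 22 draws the equilibria towards 23. C2 and C3 are untouched, since the C3–H bond is not acidified in any intermediate.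

**Compound list**

1 | 3,4,5-trimethoxybenzaldehyde | COc1cc(C=O)cc(OC)c1OC | starting material
2 | (1S,2S)-2-methyl-1-(3,4,5-trimethoxyphenyl)but-3-en-1-yl bis(isopinocampheyl)borinate | O(B([C@@H]1C[C@@H]2C[C@H]([C@H]1C)C2(C)C)[C@@H]1C[C@@H]2C[C@H]([C@H]1C)C2(C)C)[C@H](c1cc(OC)c(OC)c(OC)c1)[C@H](C=C)C | intermediate
3 | (1S,2S)-2-methyl-1-(3,4,5-trimethoxyphenyl)but-3-en-1-ol | O[C@H](c1cc(OC)c(OC)c(OC)c1)[C@H](C=C)C | intermediate
4 | O-boryl, C-boryl bis(9-BBN) adduct of 3 | O(B1C2CCCC1CCC2)[C@H](c1cc(OC)c(OC)c(OC)c1)[C@H](CCB1C2CCCC1CCC2)C | intermediate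
5 | (1S,2S)-2-methyl-1-(3,4,5-trimethoxyphenyl)butane-1,4-diol | O[C@H](c1cc(OC)c(OC)c(OC)c1)[C@H](CCO)C | intermediate
6 | (4S,5S)-4-methyl-5-(3,4,5-trimethoxyphenyl)oxolan-2-ol (anomeric mixture) | O1[C@H](c2cc(OC)c(OC)c(OC)c2)[C@H](CC1O)C | intermediate
7 | (4S,5S)-4-methyl-5-(3,4,5-trimethoxyphenyl)oxolan-2-one | O1[C@H](c2cc(OC)c(OC)c(OC)c2)[C@H](CC1=O)C | intermediate
8 | lithium (4S,5S)-2-(2-methoxy-2-oxoethyl)-4-methyl-5-(3,4,5-trimethoxyphenyl)oxolan-2-olate | O1[C@H](c2cc(OC)c(OC)c(OC)c2)[C@H](CC1([O-])CC(=O)OC)C.[Li+] | intermediate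
9 | methyl 2-[(4S,5S)-2-hydroxy-4-methyl-5-(3,4,5-trimethoxyphenyl)oxolan-2-yl]acetate | O1[C@H](c2cc(OC)c(OC)c(OC)c2)[C@H](CC1(O)CC(=O)OC)C | intermediate
10 | methyl (2E)-2-[(4S,5S)-4-methyl-5-(3,4,5-trimethoxyphenyl)oxolan-2-ylidene]acetate | O1[C@H](c2cc(OC)c(OC)c(OC)c2)[C@H](C/C1=C\C(=O)OC)C | intermediate
11 | potassium (2E)-2-[(4S,5S)-4-methyl-5-(3,4,5-trimethoxyphenyl)oxolan-2-ylidene]acetate | O1[C@H](c2cc(OC)c(OC)c(OC)c2)[C@H](C/C1=C\C(=O)[O-])C.[K+] | intermediate
12 | methyl methoxyacetate | COCC(=O)OC | starting material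
13 | lithium enolate of methyl methoxyacetate | COC=C(OC)[O-].[Li+] | intermediate
14 | methyl 2-methoxypent-4-enoate (racemic) | C=CCC(OC)C(=O)OC | intermediate
15 | diisobutylaluminium hemiacetal of 14 | C=CCC(OC)C(OC)O[Al](CC(C)C)CC(C)C | intermediate
16 | 2-methoxypent-4-enal (racemic) | C=CCC(OC)C=O | intermediate
17 | (2R,5R)-2,5-diphenylpyrrolidine | N1[C@@H](c2ccccc2)CC[C@@H]1c1ccccc1 | starting material
18 | (2R,5R)-1-[(1Z)-2-methoxypenta-1,4-dien-1-yl]-2,5-diphenylpyrrolidine | CO/C(CC=C)=C\N1[C@@H](c2ccccc2)CC[C@@H]1c1ccccc1 | intermediate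
19 | (2E)-2-[(4S,5S)-4-methyl-5-(3,4,5-trimethoxyphenyl)oxolan-2-ylidene]acetyl chloride | O1[C@H](c2cc(OC)c(OC)c(OC)c2)[C@H](C/C1=C\C(Cl)=O)C | intermediate
20 | 2-[(4S,5S)-4-methyl-5-(3,4,5-trimethoxyphenyl)-4,5-dihydrofuran-2-yl]ethen-1-one (vinylketene) | O1[C@H](c2cc(OC)c(OC)c(OC)c2)[C@H](C=C1C=C=O)C | intermediate
21 | iminium dienolate from C5–C6 bond formation, (R) at the new quaternary carbon | O1[C@H](c2cc(OC)c(OC)c(OC)c2)[C@H](C=C1C=C([O-])[C@@](OC)(CC=C)C=[N+]1[C@@H](c2ccccc2)CC[C@@H]1c1ccccc1)C | intermediate
22 | (2S,3S,5R)-5-allyl-4-[(2R,5R)-2,5-diphenylpyrrolidin-1-yl]-5-methoxy-3-methyl-2-(3,4,5-trimethoxyphenyl)-3,3a,4,5-tetrahydrobenzofuran-6(2H)-one (C3a and C4 transient, not defined) | C=CC[C@@]1(OC)C(N3[C@@H](c4ccccc4)CC[C@@H]3c3ccccc3)C2C(=CC1=O)O[C@H](c1cc(OC)c(OC)c(OC)c1)[C@H]2C | intermediate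
23 | (2S,3S,5R)-5-allyl-5-methoxy-3-methyl-2-(3,4,5-trimethoxyphenyl)-2,3-dihydrobenzofuran-6(5H)-one | C=CC[C@@]1(OC)C=C2C(=CC1=O)O[C@H](c1cc(OC)c(OC)c(OC)c1)[C@H]2C | target

**Step count and risks**

Total step count: 10. Longest linear sequence: 7 (steps 1–6, then step 10).

Steps most likely to fail:

1. Step 10 (proposed new method). The facial discrimination at C5 may be poor (enamine geometry not uniform, or shielding by the phenyl group too weak), the dienolate may close through its α-carbon, or the Mannich closure at the hindered iminium carbon may be slow. Fallback, from 11 back to 23: acid chloride 19 is generated from 11 as before and combined with the achiral enamine (E)-1-(penta-1,4-dien-1-yl)pyrrolidine F1 (from pent-4-enal and pyrrolidine) and iPr2NEt. The precedented vinylketene–enamine annulation, loss of pyrrolidine and tautomerisation should give the phenol (2S,3S)-5-allyl-3-methyl-2-(3,4,5-trimethoxyphenyl)-2,3-dihydrobenzofuran-6-ol F2. Wessely-type oxidative methoxylation of F2 (Pb(OAc)4, MeOH, 0 °C), the dearomatisation used for ortho-allylphenols of this neolignan class, should then give 23 together with its C5 epimer. The two are diastereomers and would be separated by chromatography.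

2. Step 9. Condensation of the hindered amine with the α-branched aldehyde may stay incomplete, and the volatile aldehyde may be lost or self-condense. Fallback, from 14 and 17 back to 18: Me3Al-mediated aminolysis of ester 14 with amine 17 should give the amide (2R,5R)-1-(2-methoxypent-4-enoyl)-2,5-diphenylpyrrolidine F3 (epimers at the α-carbon, of no consequence). Hydrosilylation of F3 with (Me2HSi)2O and IrCl(CO)(PPh3)2 (cat.) in toluene should give the O-silyl hemiaminal F4, which loses the silanol on warming to give enamine 18 under water-free conditions; a trace of PhCO2H would then equilibrate the geometry.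

3. Step 6. Cleavage of the deactivated vinylogous carbonate ester may be slow or unselective (conjugate addition of silanolate, ring opening), and the salt may decarboxylate on handling. Fallback, from 7 back to 11: Petasis methylenation of lactone 7 (Cp2TiMe2, toluene, 65 °C) should give the exocyclic enol ether (2S,3S)-3-methyl-5-methylidene-2-(3,4,5-trimethoxyphenyl)oxolane F5. C-acylation of F5 with Cl3CCOCl and pyridine (CH2Cl2, 0 °C) should give the β-alkoxyvinyl trichloromethyl ketone (3E)-1,1,1-trichloro-3-[(4S,5S)-4-methyl-5-(3,4,5-trimethoxyphenyl)oxolan-2-ylidene]propan-2-one F6. Haloform-type cleavage of F6 with aqueous KOH in THF should then give carboxylate 11.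

**Further compounds**

F1 | step 10 | (E)-1-(penta-1,4-dien-1-yl)pyrrolidine | C=CC/C=C/N1CCCC1
F2 | step 10 | (2S,3S)-5-allyl-3-methyl-2-(3,4,5-trimethoxyphenyl)-2,3-dihydrobenzofuran-6-ol | C=CCc1cc2c(cc1O)O[C@H](c1cc(OC)c(OC)c(OC)c1)[C@H]2C
F3 | step 9 | (2R,5R)-1-(2-methoxypent-4-enoyl)-2,5-diphenylpyrrolidine | C=CCC(OC)C(=O)N1[C@@H](c2ccccc2)CC[C@@H]1c1ccccc1
F4 | step 9 | O-(1,1,3,3-tetramethyldisiloxanyl) hemiaminal of F3 | C=CCC(OC)C(O[Si](C)(C)O[SiH](C)C)N1[C@@H](c2ccccc2)CC[C@@H]1c1ccccc1
F5 | step 6 | (2S,3S)-3-methyl-5-methylidene-2-(3,4,5-trimethoxyphenyl)oxolane | O1[C@H](c2cc(OC)c(OC)c(OC)c2)[C@H](CC1=C)C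
F6 | step 6 | (3E)-1,1,1-trichloro-3-[(4S,5S)-4-methyl-5-(3,4,5-trimethoxyphenyl)oxolan-2-ylidene]propan-2-one | O1[C@H](c2cc(OC)c(OC)c(OC)c2)[C@H](C/C1=C\C(=O)C(Cl)(Cl)Cl)C
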